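The ring atoms follow the target SMILES: C1 (CHOAc), C2, C3 (CHMe), C4 (CHOH), C5 (C=O), C6, C7, C8=C9, C10 (CHOAc); ring A is C2–C7, ring B C1/C2/C7–C10. The plan rests on seeing that C5, C10 and C1, contiguous once a C5–C10 bond is reinstated, are the hydroxyl and methoxy carbons of syringol. Oxidising syringol to its ortho-quinone monoketal and trapping it with a (Z)-propenyl ether of (R)-1-(2-naphthyl)ethanol forges C2–C3 and C4–C5 in one operation, giving a bicyclo[2.2.2]octenone that holds ring A and four stereocentres. Isopropenyl addition at C10 and anionic oxy-Cope rearrangement (C5–C10 broken, C7–C8 made) then unfold it into the cis-decalin.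

Key step: step 3

Notation: β is the face of the ring-fusion hydrogens H2 and H7, α the opposite face; R* = (R)-1-(naphthalen-2-yl)ethyl, chosen because it tolerates the acid of steps 7 and 10 yet is cleaved by DDQ in step 13.

Assumption: the sense of facial induction is taken from the conformational model given in step 3; should experiment show the opposite sense, the enantiomeric alcohol would be used with no other change.

Step 1
Reactants: 1 (R)-1-(naphthalen-2-yl)ethan-1-ol; 2 allyl bromide
Product: 3 2-[(1R)-1-(prop-2-en-1-yloxy)ethyl]naphthalene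
Conditions: NaH, THF/DMF, 0 °C → rt
Reagents that add atoms: none
Why: Williamson ether synthesis (SN2 of the sodium alkoxide on the allylic bromide); the carbinol centre is not touched, so (R) is retained.

Step 2
Reactants: 3 2-[(1R)-1-(prop-2-en-1-yloxy)ethyl]naphthalene
Product: 4 2-[(1R)-1-{[(1Z)-prop-1-en-1-yl]oxy}ethyl]naphthalene
Conditions: KOtBu (0.3 equiv), DMSO, rt
Reagents that add atoms: none
Why: Base-mediated allyl-to-propenyl ether isomerisation, in which the potassium-bridged cisoid oxyallyl anion is reprotonated at the terminus to give the (Z)-enol ether under kinetic control, while the far less acidic benzylic C–H is left alone.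

Step 3
Reactants: 5 2,6-dimethoxyphenol; 4 2-[(1R)-1-{[(1Z)-prop-1-en-1-yl]oxy}ethyl]naphthalene
Product: 7 (1S,4S,7R,8R)-7-[(1R)-1-(naphthalen-2-yl)ethoxy]-1,3,3-trimethoxy-8-methylbicyclo[2.2.2]oct-5-en-2-one, via 2,6,6-trimethoxycyclohexa-2,4-dien-1-one 6 (not isolated)
Conditions: PhI(OAc)2 (slow addition), NaHCO3, MeOH, 0 °C → rt, 4 in excess (3 equiv, surplus recovered)
Reagents that add atoms: methanol, CO
Why: Proposed new method: the in situ oxidation of a 2-methoxyphenol to a cyclohexa-2,4-dienone dimethyl ketal and its inverse-demand Diels–Alder reaction with enol ethers are established, whereas control of the absolute sense by an O-(1-arylethyl) group in this cycloaddition is untested, the closest known reaction type being auxiliary-directed [2+2] and [4+2] cycloadditions of enol ethers of chiral 1-arylethanols. PhI(OAc)2 exchanges a ligand for the phenoxide and collapses with loss of iodobenzene while methanol adds at C1, giving dienone 6, whose electron-poor diene C5=C6–C7=C2 then reacts concertedly but asynchronously with 4. Ring A (C2–C3–C4–C5–C6–C7) is closed by this intermolecular suprafacial [4+2] addition, the nucleophilic CHMe carbon C3 bonding to the δ-carbon C2 (largest LUMO coefficient) and the oxygen-bearing C4 to C5, which is the ortho orientation always seen with such dienones. C3 and C4 emerge cis because the (Z)-geometry is conserved, and C2 and C5 follow from the endo transition state that places ether oxygen and methyl under the diene, i.e. syn to the new C6=C7 bridge. The absolute configuration of all four centres depends on which enol-ether face is attacked: in the s-trans conformer imposed by the (Z)-methyl, with the carbinol C–H eclipsing the C4–H bond to avoid A(1,3) strain, the naphthyl group covers one face and the small methyl the other, and for the (R)-ether the open face is the one that leads to 7. Excess 4 and slow addition of the oxidant hold back dimerisation of 6, and NaHCO3 keeps the liberated acetic acid from adding methanol to the enol ether.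

Step 4
Reactants: 7 (1S,4S,7R,8R)-7-[(1R)-1-(naphthalen-2-yl)ethoxy]-1,3,3-trimethoxy-8-methylbicyclo[2.2.2]oct-5-en-2-one; 8 isopropenylmagnesium bromide
Product: 9 (1S,2S,4S,7R,8R)-7-[(1R)-1-(naphthalen-2-yl)ethoxy]-1,3,3-trimethoxy-8-methyl-2-(prop-1-en-2-yl)bicyclo[2.2.2]oct-5-en-2-ol
Conditions: THF, −78 → 0 °C; aqueous work-up
Reagents that add atoms: none
Why: Grignard 1,2-addition to the non-enolisable bridged ketone from the open face beside the C6=C7 bridge (the other face is screened by the exo hydrogens of the C3–C4 bridge), which sets C10 with the isopropenyl group syn to the alkene as the rearrangement requires.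

Step 5
Reactants: 9 (1S,2S,4S,7R,8R)-7-[(1R)-1-(naphthalen-2-yl)ethoxy]-1,3,3-trimethoxy-8-methyl-2-(prop-1-en-2-yl)bicyclo[2.2.2]oct-5-en-2-ol
Product: 11 cis-decalin silyl enol ether [C1(OMe)2; C9=C10 bearing C10–OSiMe3 and C9–Me; C5(OMe)=C6; C4 β-OR*; C3 β-Me; H2/H7 β], via potassium enolate 10 (not isolated)
Conditions: KH, 18-crown-6, THF, 0 °C → rt; then Me3SiCl, −78 °C
Reagents that add atoms: chlorotrimethylsilane, C[Si](C)(C)Cl
Why: Anionic oxy-Cope rearrangement of the potassium alkoxide of the 1,5-diene C8=C9–C10–C5–C6=C7 through the enforced boat transition state breaks C5–C10 and forms C7–C8 on the face from which the C1–C10 bridge departs, so C7 is set cis to C2, and O-silylation traps the regiodefined enolate.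

Step 6
Reactants: 11 cis-decalin silyl enol ether
Product: 12 cis-decalin enone [C8=C9(Me)–C10(=O); C1(OMe)2; C5(OMe)=C6; C4 β-OR*; C3 β-Me; H2/H7 β]
Conditions: Pd(OAc)2 (1.1 equiv), MeCN, rt
Reagents that add atoms: none
Why: Saegusa–Ito oxidation, in which the divalent palladium enolate at C9 undergoes syn β-hydride elimination toward the ring carbon C8 to give the conjugated endocyclic enone, the methyl enol ether of ring A reacting far more slowly than the silyl enol ether.

Step 7
Reactants: 12 cis-decalin enone
Product: 14 hydroxy ketone [C5 ketone with C6 H2; C10 α-OH; C8=C9(Me); C1(OMe)2; C4 β-OR*; C3 β-Me; H2/H7 β], via C10 α-allylic alcohol 13 (not isolated)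
Conditions: NaBH4, CeCl3·7H2O, MeOH, −40 °C; then aq. oxalic acid, THF, 0 °C → rt
Reagents that add atoms: water, O
Why: Luche 1,2-reduction with hydride delivered to C10 from the convex β face (the α face is covered by ring A, whose C3 stands axial on ring B) gives the α-alcohol, and dilute oxalic acid then hydrolyses only the electron-rich C5 enol ether because the α-oxygenated, hindered C1 ketal ionises much more slowly.

Step 8
Reactants: 14 hydroxy ketone; 15 acetone
Product: 16 aldol adduct [as 14 with a 2-hydroxypropan-2-yl group on C6, expected β (anti to C8); configuration at C6 immaterial]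
Conditions: LiN(iPr)2 (2.2 equiv), THF, −78 °C; acetone, −78 °C; AcOH quench at −78 °C
Reagents that add atoms: none
Why: Directed aldol addition, with kinetic deprotonation of the alkoxide ketone at the unhindered C6 methylene rather than at the tertiary, ether-flanked C4–H, followed by addition of the lithium enolate to acetone; the new C6 centre disappears in step 9.

Step 9
Reactants: 16 aldol adduct
Product: 18 isopropylidene enone [C6=CMe2; C5 ketone; C10 α-OAc; C8=C9(Me); C1(OMe)2; C4 β-OR*; C3 β-Me; H2/H7 β], via bis-acetate 17 (not isolated)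
Conditions: Ac2O, 4-(dimethylamino)pyridine, Et3N, CH2Cl2, rt; then 1,8-diazabicyclo[5.4.0]undec-7-ene, rt
Reagents that add atoms: acetic anhydride, CC(=O)OC(C)=O
Why: Nucleophile-catalysed acetylation of both hydroxyls followed by E1cB elimination of the tertiary β-acetoxy ketone, which can only give the conjugated C6 isopropylidene, while the C10 acetate installed here is the one the target carries.

Step 10
Reactants: 18 isopropylidene enone
Product: 19 C1 ketone [as 18 with C1=O in place of the dimethyl ketal]
Conditions: p-toluenesulfonic acid monohydrate (cat.), acetone/H2O, 40 °C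
Reagents that add atoms: water, O
Why: Acid-catalysed ketal hydrolysis driven by exchange into acetone, under which the secondary naphthylethyl ether, the allylic acetate and the enone should persist and enolisation toward C2 is slow.

Step 11
Reactants: 19 C1 ketone
Product: 20 C1 α-alcohol [as 19 with C1 α-OH]
Conditions: NaBH4, MeOH/CH2Cl2, −78 °C
Reagents that add atoms: none
Why: Chemoselective borohydride reduction of the activated α-acetoxy ketone in preference to the hindered, conjugated C5 ketone, with axial hydride attack from the β face (the α face is blocked by C3 on C2 and by the C10 acetate) giving the α-alcohol; any 1,2-acetyl shift is harmless because step 12 acetylates both positions.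

Step 12
Reactants: 20 C1 α-alcohol
Product: 21 (3R,4R,4aS,5R,6S,8aR)-4,7-dimethyl-3-[(1R)-1-(naphthalen-2-yl)ethoxy]-2-oxo-1-(propan-2-ylidene)-1,2,3,4,4a,5,6,8a-octahydronaphthalene-5,6-diyl diacetate
Conditions: Ac2O, pyridine, 4-(dimethylamino)pyridine (cat.), CH2Cl2, rt
Reagents that add atoms: acetic anhydride, CC(=O)OC(C)=O
Why: Standard acetylation of the only free hydroxyl, the C4 oxygen being masked by the auxiliary.

Step 13
Reactants: 21 the diacetate ether
Product: 22 (3R,4R,4aS,5R,6S,8aR)-3-hydroxy-4,7-dimethyl-2-oxo-1-(propan-2-ylidene)-1,2,3,4,4a,5,6,8a-octahydronaphthalene-5,6-diyl diacetate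
Conditions: 2,3-dichloro-5,6-dicyano-1,4-benzoquinone (DDQ), CH2Cl2/pH 7 buffer, rt
Reagents that add atoms: none
Why: Oxidative cleavage of a naphthylmethyl-type ether by hydride abstraction from the benzylic C–H and hydrolysis of the resulting oxocarbenium ion, to which acetates, the enone and the isolated alkene are inert.

Step 14
Reactants: 22 the C4 epimer of the target
Product: 23 (3S,4R,4aS,5R,6S,8aR)-3-hydroxy-4,7-dimethyl-2-oxo-1-(propan-2-ylidene)-1,2,3,4,4a,5,6,8a-octahydronaphthalene-5,6-diyl diacetate
Conditions: 1,8-diazabicyclo[5.4.0]undec-7-ene (cat.), toluene, rt → 40 °C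
Reagents that add atoms: none
Why: Base-mediated epimerisation of the α-ketol through the C4=C5 enediolate under thermodynamic control, which should favour 23 because its C4 hydroxyl is equatorial, trans to the C3 methyl and hydrogen-bonded to the C5 carbonyl, whereas in 22 it is axial; any C4 epimer formed in earlier basic steps converges here.

Compound list
1 | (R)-1-(naphthalen-2-yl)ethan-1-ol | C[C@@H](O)c1ccc2ccccc2c1 | starting material
2 | allyl bromide | C=CCBr | starting material
3 | 2-[(1R)-1-(prop-2-en-1-yloxy)ethyl]naphthalene | C=CCO[C@H](C)c1ccc2ccccc2c1 | intermediate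
4 | 2-[(1R)-1-{[(1Z)-prop-1-en-1-yl]oxy}ethyl]naphthalene | C/C=C\O[C@H](C)c1ccc2ccccc2c1 | intermediate
5 | 2,6-dimethoxyphenol | COc1cccc(OC)c1O | starting material
6 | 2,6,6-trimethoxycyclohexa-2,4-dien-1-one | COC1=CC=CC(OC)(OC)C1=O | intermediate
7 | (1S,4S,7R,8R)-7-[(1R)-1-(naphthalen-2-yl)ethoxy]-1,3,3-trimethoxy-8-methylbicyclo[2.2.2]oct-5-en-2-one (ether and methyl syn to the C5=C6 bridge of the bicycle) | CO[C@@]12C=C[C@@H]([C@@H](C)[C@H]1O[C@H](C)c3ccc4ccccc4c3)C(OC)(OC)C2=O | intermediate
8 | isopropenylmagnesium bromide | CC(=C)[Mg]Br | starting material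
9 | (1S,2S,4S,7R,8R)-7-[(1R)-1-(naphthalen-2-yl)ethoxy]-1,3,3-trimethoxy-8-methyl-2-(prop-1-en-2-yl)bicyclo[2.2.2]oct-5-en-2-ol (isopropenyl syn to the alkene bridge) | CO[C@@]12C=C[C@@H]([C@@H](C)[C@H]1O[C@H](C)c3ccc4ccccc4c3)C(OC)(OC)[C@]2(O)C(C)=C | intermediate
10 | potassium C9=C10 enolate of the cis-decalin [C1(OMe)2; C5(OMe)=C6; C4 β-OR*; C3 β-Me; H2/H7 β] | COC1(OC)[C@@H]2[C@@H](C)[C@@H](O[C@H](C)c3ccc4ccccc4c3)C(OC)=C[C@@H]2CC(C)=C1[O-].[K+] | intermediate
11 | cis-decalin silyl enol ether [C10–OSiMe3 on C9=C10; otherwise as 10] | COC1(OC)[C@@H]2[C@@H](C)[C@@H](O[C@H](C)c3ccc4ccccc4c3)C(OC)=C[C@@H]2CC(C)=C1O[Si](C)(C)C | intermediate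
12 | cis-decalin enone [C8=C9(Me)–C10(=O); C1(OMe)2; C5(OMe)=C6; C4 β-OR*; C3 β-Me; H2/H7 β] | COC1(OC)[C@@H]2[C@@H](C)[C@@H](O[C@H](C)c3ccc4ccccc4c3)C(OC)=C[C@@H]2C=C(C)C1=O | intermediate
13 | C10 α-allylic alcohol [as 12 with C10 α-OH] | COC1(OC)[C@@H]2[C@@H](C)[C@@H](O[C@H](C)c3ccc4ccccc4c3)C(OC)=C[C@@H]2C=C(C)[C@@H]1O | intermediate
14 | hydroxy ketone [C5=O, C6 H2; C10 α-OH; C8=C9(Me); C1(OMe)2; C4 β-OR*; C3 β-Me; H2/H7 β] | COC1(OC)[C@@H]2[C@@H](C)[C@@H](O[C@H](C)c3ccc4ccccc4c3)C(=O)C[C@@H]2C=C(C)[C@@H]1O | intermediate
15 | acetone | CC(C)=O | starting material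
16 | aldol adduct [as 14 with β-C(CH3)2OH on C6] | COC1(OC)[C@@H]2[C@@H](C)[C@@H](O[C@H](C)c3ccc4ccccc4c3)C(=O)[C@@H](C(C)(C)O)[C@@H]2C=C(C)[C@@H]1O | intermediate
17 | bis-acetate of 16 [C10 α-OAc; side-chain tertiary OAc] | COC1(OC)[C@@H]2[C@@H](C)[C@@H](O[C@H](C)c3ccc4ccccc4c3)C(=O)[C@@H](C(C)(C)OC(C)=O)[C@@H]2C=C(C)[C@@H]1OC(C)=O | intermediate
18 | isopropylidene enone [C6=CMe2; C5=O; C10 α-OAc; C8=C9(Me); C1(OMe)2; C4 β-OR*; C3 β-Me; H2/H7 β] | COC1(OC)[C@@H]2[C@@H](C)[C@@H](O[C@H](C)c3ccc4ccccc4c3)C(=O)C(=C(C)C)[C@@H]2C=C(C)[C@@H]1OC(C)=O | intermediate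
19 | C1 ketone [as 18 with C1=O] | O=C1[C@@H]2[C@@H](C)[C@@H](O[C@H](C)c3ccc4ccccc4c3)C(=O)C(=C(C)C)[C@@H]2C=C(C)[C@@H]1OC(C)=O | intermediate
20 | C1 α-alcohol [as 19 with C1 α-OH] | O[C@@H]1[C@@H]2[C@@H](C)[C@@H](O[C@H](C)c3ccc4ccccc4c3)C(=O)C(=C(C)C)[C@@H]2C=C(C)[C@@H]1OC(C)=O | intermediate
21 | (3R,4R,4aS,5R,6S,8aR)-4,7-dimethyl-3-[(1R)-1-(naphthalen-2-yl)ethoxy]-2-oxo-1-(propan-2-ylidene)-1,2,3,4,4a,5,6,8a-octahydronaphthalene-5,6-diyl diacetate | CC(=O)O[C@@H]1[C@@H]2[C@@H](C)[C@@H](O[C@H](C)c3ccc4ccccc4c3)C(=O)C(=C(C)C)[C@@H]2C=C(C)[C@@H]1OC(C)=O | intermediate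
22 | (3R,4R,4aS,5R,6S,8aR)-3-hydroxy-4,7-dimethyl-2-oxo-1-(propan-2-ylidene)-1,2,3,4,4a,5,6,8a-octahydronaphthalene-5,6-diyl diacetate (C4 epimer of the target) | CC(=O)O[C@@H]1[C@@H]2[C@@H](C)[C@@H](O)C(=O)C(=C(C)C)[C@@H]2C=C(C)[C@@H]1OC(C)=O | intermediate
23 | (3S,4R,4aS,5R,6S,8aR)-3-hydroxy-4,7-dimethyl-2-oxo-1-(propan-2-ylidene)-1,2,3,4,4a,5,6,8a-octahydronaphthalene-5,6-diyl diacetate | CC(=O)O[C@@H]1[C@@H]2[C@@H](C)[C@H](O)C(=O)C(=C(C)C)[C@@H]2C=C(C)[C@@H]1OC(C)=O | target

Total step count: 14. Longest linear sequence: 14 steps (1 → 23); 5, 8 and 15 enter as commercial partners in steps 3, 4 and 8.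

Steps most likely to fail

Step 3. The naphthylethyl group may discriminate too weakly between the two faces of the enol ether, so that both endo adducts form. Fallback (known chemistry), setting out from 4 and 5 and returning at 7: induction is given up and the ether serves as a covalent resolving group. The cycloaddition is run for conversion only and delivers 7 together with the diastereomeric endo adduct F1, which has the mirror-image bicycle but the same (R)-ether centre. Being diastereomers, the two are separated by chromatography or crystallisation, and 7 continues with step 4.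

Step 7. Hydride may be delivered to the wrong face of C10, giving the β-alcohol. Fallback, setting out from 12 and returning at 13: substrate control is replaced by reagent control in a Corey–Bakshi–Shibata reduction. The catalyst is 1-methyl-3,3-diphenyltetrahydro-1H,3H-pyrrolo[1,2-c][1,3,2]oxazaborole (enantiomer giving the C10 α-alcohol) with catecholborane in toluene at −78 °C. The quaternary ketal carbon C1 is taken as the large and the alkenyl carbon C9 as the small substituent, so that with the chosen enantiomer hydride arrives on the β face. The oxalic acid treatment then gives 14 as in the main route. This fallback makes no new compound (F0).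

Step 14. The equilibrium may not lie far enough on the side of 23, or the base may deconjugate the isopropylidene ketone before equilibration is complete. Fallback, setting out from 22 and returning at 23: the thermodynamic epimerisation is replaced by a stereospecific SN2 inversion. Mitsunobu reaction of 22 (PPh3, diisopropyl azodicarboxylate, formic acid, THF, 0 °C → rt) gives the inverted C4 formate of the target F2. Its formyl group is removed selectively in the presence of the two acetates with KHCO3 in MeOH/H2O at 0 °C, giving 23.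

Further compounds
F1 | step 3 | (1R,4R,7S,8S)-7-[(1R)-1-(naphthalen-2-yl)ethoxy]-1,3,3-trimethoxy-8-methylbicyclo[2.2.2]oct-5-en-2-one (diastereomeric endo adduct) | CO[C@]12C=C[C@H]([C@H](C)[C@@H]1O[C@H](C)c3ccc4ccccc4c3)C(OC)(OC)C2=O
F0 | step 7 | none | none
F2 | step 14 | (3S,4R,4aS,5R,6S,8aR)-3-(formyloxy)-4,7-dimethyl-2-oxo-1-(propan-2-ylidene)-1,2,3,4,4a,5,6,8a-octahydronaphthalene-5,6-diyl diacetate (C4 formate of the target) | CC(=O)O[C@@H]1[C@@H]2[C@@H](C)[C@H](OC=O)C(=O)C(=C(C)C)[C@@H]2C=C(C)[C@@H]1OC(C)=O
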